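**Plan**

1. Locants: ring A is the tribromomethoxyphenyl ring (C1 carries the ether oxygen). Ring B is the dibromophenol ring (C1' OAr, C2' H, C3' Br, C4' H, C5' Br, C6' OH); the primed locants are kept for the five-membered precursors.
2. Retrosynthesis: cut C3'–Br first (late bromination para to the phenol). Then cut the ring bonds C4'–C5' and C5'–C6', which removes C5' with its bromine as dibromocarbene and leaves a 2-silyloxy-3-aryloxycyclopentadiene. Then cut O–C1' (phenoxide plus 2,3-epoxycyclopentanone), and in ring A the C2–Br bond and the C1–O bond (from a formyl carbon).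
3. Enabling feature: in ring B the brominated C5' lies between C4'–H and the phenol carbon C6', which itself neighbours the ether carbon C1'. A CBr unit next to an oxygenated carbon is what carbene insertion into a cyclic silyl enol ether delivers, and the C3' methylene lets the new ring aromatize without an oxidant.
4. Forward order: ring A is bought aromatic and adjusted (O-methylation, Baeyer–Villiger, ortho-bromination). The five-membered carbocycle from cyclopent-2-en-1-one is joined through O–C1'. Ring B arises last by one-carbon ring expansion, followed by para-bromination.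
5. Stereochemistry: the target is achiral and has no stereocentre; the stereocentres of the racemic epoxide, hydroxy ketone and cyclopropane intermediates are all destroyed on the way.

Key step: step 7

Remark: all chiral intermediates are racemic; SMILES with stereodescriptors show one enantiomer only to fix the relative configuration.

**Route**

Step 1
Reactants: 1 3,5-dibromo-2-hydroxybenzaldehyde
Product: 2 3,5-dibromo-2-methoxybenzaldehyde
Conditions: MeI, K2CO3, DMF, 25 °C
Reagents that add atoms: iodomethane, CI
Why: Williamson O-methylation of the acidic phenol flanked by bromine and formyl should go readily in DMF and installs the methoxy group that later directs aryl migration.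

Step 2
Reactants: 2 3,5-dibromo-2-methoxybenzaldehyde
Product: 4 3,5-dibromo-2-methoxyphenol, via aryl formate 3 (not isolated)
Conditions: mCPBA, CH2Cl2, 40 °C; NaHCO3 wash; then K2CO3 (0.2 equiv), MeOH, 25 °C
Reagents that add atoms: meta-chloroperoxybenzoic acid, OOC(=O)c1cccc(Cl)c1
Why: In this Baeyer–Villiger (Dakin-type) oxidation the ortho-methoxy group should make the aryl group migrate in preference to hydride, and methanolysis of the formate leaves the phenol oxygen where the formyl carbon was.

Step 3
Reactants: 4 3,5-dibromo-2-methoxyphenol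
Product: 5 2,3,5-tribromo-6-methoxyphenol
Conditions: NBS (1.0 equiv), i-Pr2NH (0.1 equiv), CH2Cl2, 0 °C
Reagents that add atoms: N-bromosuccinimide, O=C1CCC(=O)N1Br
Why: Amine-mediated electrophilic aromatic bromination delivers bromine ortho to the hydroxyl through a hydrogen-bonded N-bromoamine, and the only open ortho position is C6 while the para position is shielded between two bromines.

Step 4
Reactants: 6 cyclopent-2-en-1-one
Product: 7 6-oxabicyclo[3.1.0]hexan-2-one (2,3-epoxycyclopentanone)
Conditions: H2O2 (30% aq), NaOH (cat.), MeOH, 0 °C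
Reagents that add atoms: hydrogen peroxide, OO
Why: In the Weitz–Scheffer epoxidation hydroperoxide adds in conjugate fashion and the enolate closes the oxirane, which can only be cis-fused, so the racemic epoxy ketone should result.

Step 5
Reactants: 5 2,3,5-tribromo-6-methoxyphenol; 7 6-oxabicyclo[3.1.0]hexan-2-one
Product: 9 2-(2,3,5-tribromo-6-methoxyphenoxy)cyclopent-2-en-1-one, via trans hydroxy ketone 8 (not isolated)
Conditions: Cs2CO3 (0.3 equiv), DMF, 25 → 70 °C
Reagents that add atoms: none
Why: The phenoxide should open the oxirane by SN2 attack at the carbon alpha to the carbonyl (inversion, trans product) and E1cB loss of water then gives the 2-aryloxy enone, as in the known conversion of alpha,beta-epoxy ketones into 2-alkoxy, 2-aryloxy and 2-arylthio enones, which erases both stereocentres.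

Step 6
Reactants: 9 2-(2,3,5-tribromo-6-methoxyphenoxy)cyclopent-2-en-1-one
Product: 11 2-(tert-butyldimethylsilyloxy)-3-(2,3,5-tribromo-6-methoxyphenoxy)cyclopenta-1,3-diene, via lithium dienolate 10 (not isolated)
Conditions: LiN(SiMe3)2, THF, −78 °C (9 added to the base); then TBSOTf, −78 °C; cold pentane, filtration under argon, solution used at once
Reagents that add atoms: tert-butyldimethylsilyl triflate, CC(C)(C)[Si](C)(C)OS(=O)(=O)C(F)(F)F
Why: Kinetic alpha'-deprotonation of the enone at C4' gives the cross-conjugated dienolate, which the silyl triflate traps on oxygen (kinetic silyl enol ether formation), and the hexamethyldisilazide is too weak a base to metalate the ring A C–H between the two bromines.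

Step 7
Reactants: 11 2-(tert-butyldimethylsilyloxy)-3-(2,3,5-tribromo-6-methoxyphenoxy)cyclopenta-1,3-diene; 12 bromoform
Product: 16 2-bromo-6-(2,3,5-tribromo-6-methoxyphenoxy)phenol, via dibromocyclopropane 13 (not isolated), via silyloxyarenium bromide 14 (not isolated), via aryl silyl ether 15 (not isolated)
Conditions: CHBr3 (1.5 equiv), KOtBu (3 equiv, added last in portions), pentane–toluene, −30 → 0 °C; then MeOH, K2CO3 (cat.), 25 °C
Reagents that add atoms: none
Why: Tert-butoxide frees dibromocarbene from bromoform, and the carbene adds in a concerted [2+1] cheletropic step to the C4'=C6' silyl enol ether bond of 11, closing the three-membered ring of 13 (cis-fused by necessity). The shared C4'–C6' bond of 13 then opens in a disrotatory two-electron electrocyclic process as the endo bromide leaves, pushed by the silyloxy group, so that ring B arises by ring expansion with C5' and its bromine inserted between C4' and C6' (new bonds C4'–C5' and C5'–C6'). The resulting cation 14 is the C3'-protonated form of an aryl silyl ether, so it should lose that proton to the base and give arene 15 without an oxidant, and methanolysis of the Si–O bond then frees phenol 16. The closest known reaction type is the dihalocarbene ring expansion of cyclic silyl enol ethers (1-silyloxycyclopentenes to 2-halocyclohex-2-enones, 1-silyloxyindenes to 2-halo-1-naphthols), together with the carbene ring expansion of cyclopentadienes and indenes to haloarenes. No stereocentre survives, since the two of 13 are lost on opening. The step needs the carbene to choose the silyloxy alkene over the aryloxy alkene and to arrive before the diene isomerizes: the silyl enol ether is the more electron-rich and less shielded double bond (the tribromoaryloxy group is electron-poor and twisted), and keeping the diene below 0 °C with bromoform in excess and KOtBu added last lets the more acidic haloform, not the cyclopentadiene methylene, consume the alkoxide.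

Step 8
Reactants: 16 2-bromo-6-(2,3,5-tribromo-6-methoxyphenoxy)phenol
Product: 17 2,4-dibromo-6-(2,3,5-tribromo-6-methoxyphenoxy)phenol
Conditions: Br2 (1.0 equiv), CH2Cl2–AcOH, 0 °C
Reagents that add atoms: bromine, BrBr
Why: In this electrophilic aromatic bromination both positions ortho to the free hydroxyl of ring B are occupied (C1' and C5'), so one equivalent of bromine should enter C3', para to the hydroxyl, while ring A is deactivated by three bromines and its only C–H lies between two of them.

**Compound list**

1 | 3,5-dibromo-2-hydroxybenzaldehyde (3,5-dibromosalicylaldehyde) | O=Cc1cc(Br)cc(Br)c1O | starting material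
2 | 3,5-dibromo-2-methoxybenzaldehyde | COc1c(Br)cc(Br)cc1C=O | intermediate
3 | 3,5-dibromo-2-methoxyphenyl formate (not isolated) | COc1c(Br)cc(Br)cc1OC=O | intermediate
4 | 3,5-dibromo-2-methoxyphenol | COc1c(Br)cc(Br)cc1O | intermediate
5 | 2,3,5-tribromo-6-methoxyphenol | COc1c(Br)cc(Br)c(Br)c1O | intermediate
6 | cyclopent-2-en-1-one | O=C1C=CCC1 | starting material
7 | 6-oxabicyclo[3.1.0]hexan-2-one (2,3-epoxycyclopentanone), racemic, cis-fused | O=C1CC[C@H]2O[C@@H]12 | intermediate
8 | trans-3-hydroxy-2-(2,3,5-tribromo-6-methoxyphenoxy)cyclopentan-1-one, racemic (not isolated) | O=C1CC[C@@H](O)[C@@H]1Oc1c(OC)c(Br)cc(Br)c1Br | intermediate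
9 | 2-(2,3,5-tribromo-6-methoxyphenoxy)cyclopent-2-en-1-one | O=C1CCC=C1Oc1c(OC)c(Br)cc(Br)c1Br | intermediate
10 | lithium 5-(2,3,5-tribromo-6-methoxyphenoxy)cyclopenta-1,4-dien-1-olate (not isolated) | [Li+].[O-]C1=CCC=C1Oc1c(OC)c(Br)cc(Br)c1Br | intermediate
11 | 2-(tert-butyldimethylsilyloxy)-3-(2,3,5-tribromo-6-methoxyphenoxy)cyclopenta-1,3-diene | CC(C)(C)[Si](C)(C)OC1=CCC=C1Oc1c(OC)c(Br)cc(Br)c1Br | intermediate
12 | bromoform | BrC(Br)Br | starting material
13 | 6,6-dibromo-1-(tert-butyldimethylsilyloxy)-2-(2,3,5-tribromo-6-methoxyphenoxy)bicyclo[3.1.0]hex-2-ene, racemic, cis-fused (not isolated) | CC(C)(C)[Si](C)(C)O[C@]12C(Oc3c(OC)c(Br)cc(Br)c3Br)=CC[C@H]1C2(Br)Br | intermediate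
14 | O-(tert-butyldimethylsilyl) 2-bromo-6-(2,3,5-tribromo-6-methoxyphenoxy)cyclohexa-2,5-dien-1-one oxocarbenium bromide, the C3'-protonated form of 15 (not isolated) | CC(C)(C)[Si](C)(C)[O+]=C1C(Br)=CCC=C1Oc1c(OC)c(Br)cc(Br)c1Br.[Br-] | intermediate
15 | tert-butyl[2-bromo-6-(2,3,5-tribromo-6-methoxyphenoxy)phenoxy]dimethylsilane (not isolated) | CC(C)(C)[Si](C)(C)Oc1c(Br)cccc1Oc1c(OC)c(Br)cc(Br)c1Br | intermediate
16 | 2-bromo-6-(2,3,5-tribromo-6-methoxyphenoxy)phenol | COc1c(Br)cc(Br)c(Br)c1Oc1cccc(Br)c1O | intermediate
17 | 2,4-dibromo-6-(2,3,5-tribromo-6-methoxyphenoxy)phenol (CNP0222668.0) | COc1c(Br)cc(Br)c(Br)c1Oc1cc(Br)cc(Br)c1O | target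

**Count**

Total steps: 8. Longest linear sequence: 7 steps (1 → 2 → 4 → 5 → 9 → 11 → 16 → 17; step 4 is the one-step side branch).

**Steps most likely to fail**

Step 7. The carbene may add to the aryloxy-substituted double bond, the alkoxide may deprotonate the cyclopentadiene methylene, or the diene may undergo a 1,5-hydrogen shift or Diels–Alder dimerization before cyclopropanation. Each of these diverts material to regioisomeric bromoarenes or oligomers. The fallback sets out from 5 and returns at 16, making the ether bond by nucleophilic aromatic substitution instead. Phenol 5 and 1-bromo-3-fluoro-2-nitrobenzene (K2CO3, DMF, 80 °C) should give 1-bromo-2-nitro-3-(2,3,5-tribromo-6-methoxyphenoxy)benzene F1. Reduction with Fe and NH4Cl in aqueous ethanol should give 2-bromo-6-(2,3,5-tribromo-6-methoxyphenoxy)aniline F2 with the aryl bromides intact. Diazotization (NaNO2, H2SO4, 0 °C) gives 2-bromo-6-(2,3,5-tribromo-6-methoxyphenoxy)benzenediazonium hydrogensulfate F3, and its hydrolysis with Cu2O and Cu(NO3)2 in water should give phenol 16.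

Step 6. Gamma-deprotonation or proton exchange during enolization, and hydrogen migration or dimerization of the silyloxycyclopentadiene during its non-aqueous isolation, would erode the position of the silyl enol ether double bond. The fallback sets out from 5 and returns at 16, working one oxidation level lower, where the silyl enol ether is an ordinary cyclopentene. Alkylation of 5 with 2-chlorocyclopentanone (K2CO3, NaI, acetone) should give 2-(2,3,5-tribromo-6-methoxyphenoxy)cyclopentan-1-one F4. Kinetic enolization away from the aryloxy carbon (LiN(SiMe3)2, THF, −78 °C; TBSOTf) should give tert-butyldimethyl{[5-(2,3,5-tribromo-6-methoxyphenoxy)cyclopent-1-en-1-yl]oxy}silane F5. Dibromocarbene (CHBr3, KOtBu, pentane) should give 6,6-dibromo-1-(tert-butyldimethylsilyloxy)-2-(2,3,5-tribromo-6-methoxyphenoxy)bicyclo[3.1.0]hexane F6, which on warming opens with loss of the silyl group to 2-bromo-6-(2,3,5-tribromo-6-methoxyphenoxy)cyclohex-2-en-1-one F7 (the established 2-halo enone ring expansion). Dehydrogenation with 2,3-dichloro-5,6-dicyano-1,4-benzoquinone (cat. TsOH, dioxane, 100 °C) then gives 16.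

Step 5. Oxirane opening by the hindered, weakly nucleophilic 2,6-disubstituted phenoxide may be slow, so that base-induced isomerization of the epoxy ketone to the enolized 1,2-dione takes over, or the sequence may stall at the hydroxy ketone. The fallback sets out from 5 and returns at 9, using an allylic epoxide that has no carbonyl group. Cyclopentadiene and peracetic acid (Na2CO3, CH2Cl2) give 6-oxabicyclo[3.1.0]hex-2-ene F8. The phenoxide of 5 (K2CO3, DMF, 50 °C) should open it at the allylic carbon with inversion to trans-2-(2,3,5-tribromo-6-methoxyphenoxy)cyclopent-3-en-1-ol F9. Dess–Martin periodinane should give 2-(2,3,5-tribromo-6-methoxyphenoxy)cyclopent-3-en-1-one F10. Et3N then moves the double bond into conjugation through the more acidic C–H at the aryloxy-bearing carbon to give enone 9.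

**Further compounds**

F1 | step 7 | 1-bromo-2-nitro-3-(2,3,5-tribromo-6-methoxyphenoxy)benzene | COc1c(Br)cc(Br)c(Br)c1Oc1cccc(Br)c1[N+](=O)[O-]
F2 | step 7 | 2-bromo-6-(2,3,5-tribromo-6-methoxyphenoxy)aniline | COc1c(Br)cc(Br)c(Br)c1Oc1cccc(Br)c1N
F3 | step 7 | 2-bromo-6-(2,3,5-tribromo-6-methoxyphenoxy)benzenediazonium hydrogensulfate | COc1c(Br)cc(Br)c(Br)c1Oc1cccc(Br)c1[N+]#N.OS(=O)(=O)[O-]
F4 | step 6 | 2-(2,3,5-tribromo-6-methoxyphenoxy)cyclopentan-1-one, racemic | COc1c(Br)cc(Br)c(Br)c1OC1CCCC1=O
F5 | step 6 | tert-butyldimethyl{[5-(2,3,5-tribromo-6-methoxyphenoxy)cyclopent-1-en-1-yl]oxy}silane, racemic | CC(C)(C)[Si](C)(C)OC1=CCCC1Oc1c(OC)c(Br)cc(Br)c1Br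
F6 | step 6 | 6,6-dibromo-1-(tert-butyldimethylsilyloxy)-2-(2,3,5-tribromo-6-methoxyphenoxy)bicyclo[3.1.0]hexane, racemic, cis-fused, mixture at the aryloxy carbon | CC(C)(C)[Si](C)(C)O[C@]12C(Oc3c(OC)c(Br)cc(Br)c3Br)CC[C@H]1C2(Br)Br
F7 | step 6 | 2-bromo-6-(2,3,5-tribromo-6-methoxyphenoxy)cyclohex-2-en-1-one, racemic | COc1c(Br)cc(Br)c(Br)c1OC1CCC=C(Br)C1=O
F8 | step 5 | 6-oxabicyclo[3.1.0]hex-2-ene (3,4-epoxycyclopentene), racemic, cis-fused | C1C=C[C@H]2O[C@@H]12
F9 | step 5 | trans-2-(2,3,5-tribromo-6-methoxyphenoxy)cyclopent-3-en-1-ol, racemic | O[C@@H]1CC=C[C@H]1Oc1c(OC)c(Br)cc(Br)c1Br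
F10 | step 5 | 2-(2,3,5-tribromo-6-methoxyphenoxy)cyclopent-3-en-1-one, racemic | O=C1CC=CC1Oc1c(OC)c(Br)cc(Br)c1Br
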